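**Retrosynthetic overview**
1. The last bond is O9–C13. The 9α-OH of a 6β-acetoxy furanolabdane adds to its own furan in a dearomative hydroalkoxylation, which closes the oxolane (ring C), turns the furan into the 2,3-dihydrofuran (ring D) and sets C13.
2. C11–C12 comes from a 9α,11-spiro-epoxide and furan-3-ylmethyl Grignard. The epoxide comes from the C9 ketone by methylenation and α-face epoxidation, which sets C9.
3. The 6β-hydroxy-9-ketone comes from a trans-decalin-6,9-dione. C5 and C8 are set by equilibration and C6 by α-face hydride. The extra C2 oxygen is removed by Wolff–Kishner reduction.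
4. C1–C10 and C4–C5 come from an enantioselective Diels–Alder reaction of 2,6-dimethylbenzoquinone with the silyl dienol ether of mesityl oxide, which sets C10.
5. Ring order: B (quinone, bought), then A (cycloaddition), then the furan is attached (bought, later ring D), then C (final C–O closure).

Convention: labdane/drimane numbering is used throughout. β means the face of the C10 methyl group and α the opposite face.
Assumption: the sense of induction of the chiral catalyst of step 2 is taken as drawn. If a first run shows the opposite sense, the mirror-image catalyst is used and nothing else changes. In step 11 the catalyst enantiomer that gives the drawn configuration is meant.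

**Step 1**
Reactants: 1 mesityl oxide (4-methylpent-3-en-2-one)
Product: 3 triisopropyl[(4-methylpenta-1,3-dien-2-yl)oxy]silane, via lithium dienolate 2 (not isolated)
Conditions: LDA (1.05 equiv), THF, −78 °C, 30 min; TIPSOTf (1.05 equiv), −78 → 0 °C
Reagents that add atoms: triisopropylsilyl trifluoromethanesulfonate, CC(C)[Si](OS(=O)(=O)C(F)(F)F)(C(C)C)C(C)C
Why: Kinetic α'-deprotonation of the enone gives the cross-conjugated lithium dienolate, which is O-silylated (silyl enol ether formation); no stereocentre is formed.

**Step 2**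
Reactants: 3 triisopropyl[(4-methylpenta-1,3-dien-2-yl)oxy]silane; 4 2,6-dimethyl-1,4-benzoquinone
Product: 5 cis-fused adduct (4aR,8aS)-2,5,5,8a-tetramethyl-7-(triisopropylsilyloxy)-4a,5,8,8a-tetrahydronaphthalene-1,4-dione (10β-methyl, 5β-H; C6 and C9 ketones, C7=C8 and C2=C3 double bonds)
Conditions: (R)-3,3-diphenyl-1-(2-methylphenyl)tetrahydro-1H,3H-pyrrolo[1,2-c][1,3,2]oxazaborole (20 mol %) + HNTf2 (18 mol %), 3 (1.5 equiv), CH2Cl2, −78 → −40 °C, 24 h
Reagents that add atoms: none
Why: In this enantioselective Diels–Alder reaction (chiral oxazaborolidinium cation) the catalyst binds the unhindered C6 carbonyl, the nucleophilic CH2 terminus of the 2-silyloxydiene attacks the methyl-bearing β-carbon C10 and the CMe2 terminus closes on C5, so suprafacial addition gives the cis-fused adduct and the shielded quinone face fixes the quaternary C10 (10β-methyl).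

**Step 3**
Reactants: 5 cis-fused Diels–Alder adduct
Product: 7 trans-fused 6,9-dione 2-TIPS enol ether (5α-H 8α-methyl 10β-methyl), via cis-fused 7,8-dihydro adduct 6 (not isolated)
Conditions: H2 (1 atm), 10 % Pd/C, EtOAc, rt, 2 h; filter, evaporate; NaOMe (0.2 equiv), MeOH, rt, 12 h
Reagents that add atoms: none
Why: Chemoselective catalytic hydrogenation of the electron-poor enedione C7=C8 bond (the hindered silyl enol ether stays) is followed by base-catalysed epimerisation through the C6 and C9 enolates, which sets C5 (5α-H, trans-decalin) and C8 (equatorial 8α-methyl) under thermodynamic control relative to the fixed C10.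

**Step 4**
Reactants: 7 trans-fused 6,9-dione 2-TIPS enol ether
Product: 9 6β-hydroxy-2,9-dione (4-hydroxy-2,5,5,8a-tetramethyloctahydronaphthalene-1,7-dione), via 6β-hydroxy TIPS enol ether 8 (not isolated)
Conditions: NaBH4 (0.6 equiv), MeOH/CH2Cl2 1:1, −40 °C, 2 h; then 2 M aq HCl, THF, rt, 3 h
Reagents that add atoms: none
Why: In this chemo- and diastereoselective borohydride reduction C9 is flanked by a quaternary and a tertiary carbon and C2 is masked, so only C6 reacts, hydride comes from the open α face opposite the two syn-axial β-methyl groups to give the axial 6β-alcohol, and the acidic work-up hydrolyses the silyl enol ether.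

**Step 5**
Reactants: 9 6β-hydroxy-2,9-dione
Product: 11 6β-hydroxy-11-nordriman-9-one (4-hydroxy-2,5,5,8a-tetramethyloctahydronaphthalen-1(2H)-one), via C2 hydrazone 10 (not isolated)
Conditions: N2H4·H2O (4 equiv), EtOH, 60 °C, 6 h; evaporate; KOtBu (0.5 equiv), DMSO, 25 °C, 12 h
Reagents that add atoms: none
Why: In this Wolff–Kishner reduction (mild KOtBu/DMSO variant) only the C2 ketone, flanked by two CH2 groups, condenses with hydrazine and loses N2 to give CH2, while the doubly α-branched C9 ketone stays and C8 keeps its equilibrium configuration.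

**Step 6**
Reactants: 11 6β-hydroxy-11-nordriman-9-one
Product: 12 drim-9(11)-en-6β-ol (8α-methyl, 5α-H)
Conditions: Ph3PCH3Br (4 equiv), KOtBu (4 equiv), toluene, 100 °C, 6 h
Reagents that add atoms: methyltriphenylphosphonium bromide, C[P+](c1ccccc1)(c1ccccc1)c1ccccc1.[Br-]
Why: Wittig methylenation with excess ylide in hot toluene is the standard answer to hindered, enolisable ketones; one equivalent of base is held by the free alcohol and no stereocentre changes.

**Step 7**
Reactants: 12 drim-9(11)-en-6β-ol
Product: 13 9α,11-epoxydriman-6β-ol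
Conditions: mCPBA (1.2 equiv), CH2Cl2, 0 °C, 3 h
Reagents that add atoms: 3-chloroperoxybenzoic acid, O=C(OO)c1cccc(Cl)c1
Why: In this Prilezhaev epoxidation the neighbouring axial C10 methyl blocks the β face, so oxygen is delivered from the α face, which sets C9 with O axial (α) and C11 equatorial (β).

**Step 8**
Reactants: 14 furan-3-ylmethanol
Product: 15 3-(chloromethyl)furan
Conditions: SOCl2 (1.1 equiv), pyridine (1.2 equiv), Et2O, 0 °C, 1 h; used at once
Reagents that add atoms: thionyl chloride, O=S(Cl)Cl
Why: Deoxychlorination of a primary alcohol through its chlorosulfite, with pyridine keeping the acid-sensitive furan safe; no stereocentre is involved.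

**Step 9**
Reactants: 13 9α,11-epoxydriman-6β-ol; 15 3-(chloromethyl)furan
Product: 17 15,16-epoxylabda-13(16),14-diene-6β,9α-diol, via furan-3-ylmethylmagnesium chloride 16 (not isolated)
Conditions: 15 (3.5 equiv), Mg turnings, THF, 0 °C; then Li2CuCl4 (10 mol %) and 13, THF, −30 → 0 °C; aq NH4Cl
Reagents that add atoms: none
Why: Copper-catalysed Grignard opening of the epoxide by SN2 attack at the CH2 carbon C11 forms C11–C12 and leaves the C9–O bond, and so the 9α configuration, untouched; one equivalent of Grignard is spent on the 6β-OH.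

**Step 10**
Reactants: 17 15,16-epoxylabda-13(16),14-diene-6β,9α-diol
Product: 18 6β-acetoxy-15,16-epoxylabda-13(16),14-dien-9α-ol
Conditions: Ac2O (3 equiv), DMAP (0.2 equiv), pyridine, 50 °C, 12 h
Reagents that add atoms: acetic anhydride, CC(=O)OC(C)=O
Why: DMAP-catalysed acylation esterifies the hindered secondary 6β-alcohol while the tertiary 9α-alcohol does not react; configuration is retained.

**Step 11**
Reactants: 18 6β-acetoxy-15,16-epoxylabda-13(16),14-dien-9α-ol
Product: 19 (5S,6R,8R,9R,10S,13R)-6-acetoxy-9,13;15,16-diepoxylabd-14-ene (target)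
Conditions: trans-N,N'-bis(3,5-di-tert-butylsalicylidene)-1,2-cyclohexanediaminatocobalt, C36H52CoN2O2, divalent cobalt (10 mol %, as the single enantiomer required for 13R), N-fluoro-2,4,6-trimethylpyridinium tetrafluoroborate (1.5 equiv), PhSiH3 (1.5 equiv), 2,4,6-collidine (1 equiv), PhCF3, 0 °C, Ar; filtration through basic alumina
Reagents that add atoms: none
Why: Proposed new method: a cobalt-salen hydrogen-atom-transfer/radical-polar-crossover hydroalkoxylation (closest known reaction type: the Mukaiyama-type cobalt-salen/N-fluoropyridinium/silane Markovnikov cycloetherification of unactivated alkenols, including its chiral-salen version that builds 2,2-disubstituted oxolanes enantioselectively) is applied to a furan C=C bond, where it has not been shown: the trivalent cobalt hydride gives H• to C16, the furan α-carbon next to the chain, because this yields a tertiary, oxygen-conjugated allyl radical (H-atom affinity estimated to be close to that of a 1,1-disubstituted alkene), the radical is captured by divalent cobalt and oxidised to a tetravalent alkylcobalt/2H-furanium ion pair, the 9α-OH attacks C13 in 5-exo mode and collidine takes the proton; the N–F oxidant and the silane pay for the lost aromaticity, the collidine buffer is too weakly acidic to reopen the spiro-ether, proton loss from the cation only regenerates 18, and the chiral salen pocket rather than the remote decalin chooses the furan face so that C16 lies cis to C8 on ring C, i.e. (13R), while the separable 13-epimer is re-aromatised to 18 with a trace of PPTS and recycled.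

**Compound list**
1 | mesityl oxide (4-methylpent-3-en-2-one) | CC(=O)C=C(C)C | starting material
2 | lithium 4-methylpenta-1,3-dien-2-olate | [Li+].[O-]C(=C)C=C(C)C | intermediate
3 | triisopropyl[(4-methylpenta-1,3-dien-2-yl)oxy]silane | C=C(O[Si](C(C)C)(C(C)C)C(C)C)C=C(C)C | intermediate
4 | 2,6-dimethyl-1,4-benzoquinone | CC1=CC(=O)C=C(C)C1=O | starting material
5 | cis-fused Diels–Alder adduct, 10β-methyl, 5β-H | O=C1C=C(C)C(=O)[C@@]2(C)CC(O[Si](C(C)C)(C(C)C)C(C)C)=CC(C)(C)[C@@H]12 | intermediate
6 | cis-fused 7,8-dihydro adduct (C8 epimers) | O=C1CC(C)C(=O)[C@@]2(C)CC(O[Si](C(C)C)(C(C)C)C(C)C)=CC(C)(C)[C@@H]12 | intermediate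
7 | trans-fused 6,9-dione 2-TIPS enol ether, 5α-H, 8α-methyl | O=C1C[C@@H](C)C(=O)[C@@]2(C)CC(O[Si](C(C)C)(C(C)C)C(C)C)=CC(C)(C)[C@H]12 | intermediate
8 | 6β-hydroxy-9-ketone 2-TIPS enol ether | O[C@@H]1C[C@@H](C)C(=O)[C@@]2(C)CC(O[Si](C(C)C)(C(C)C)C(C)C)=CC(C)(C)[C@H]12 | intermediate
9 | 6β-hydroxy-2,9-dione | O[C@@H]1C[C@@H](C)C(=O)[C@@]2(C)CC(=O)CC(C)(C)[C@H]12 | intermediate
10 | C2 hydrazone of 9 | O[C@@H]1C[C@@H](C)C(=O)[C@@]2(C)CC(=NN)CC(C)(C)[C@H]12 | intermediate
11 | 6β-hydroxy-11-nordriman-9-one | O[C@@H]1C[C@@H](C)C(=O)[C@@]2(C)CCCC(C)(C)[C@H]12 | intermediate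
12 | drim-9(11)-en-6β-ol | O[C@@H]1C[C@@H](C)C(=C)[C@@]2(C)CCCC(C)(C)[C@H]12 | intermediate
13 | 9α,11-epoxydriman-6β-ol | O[C@@H]1C[C@@H](C)[C@]3(CO3)[C@@]2(C)CCCC(C)(C)[C@H]12 | intermediate
14 | furan-3-ylmethanol | OCc1ccoc1 | starting material
15 | 3-(chloromethyl)furan | ClCc1ccoc1 | intermediate
16 | furan-3-ylmethylmagnesium chloride | Cl[Mg]Cc1ccoc1 | intermediate
17 | 15,16-epoxylabda-13(16),14-diene-6β,9α-diol | O[C@@H]1C[C@@H](C)[C@](O)(CCc3ccoc3)[C@@]2(C)CCCC(C)(C)[C@H]12 | intermediate
18 | 6β-acetoxy-15,16-epoxylabda-13(16),14-dien-9α-ol | CC(=O)O[C@@H]1C[C@@H](C)[C@](O)(CCc3ccoc3)[C@@]2(C)CCCC(C)(C)[C@H]12 | intermediate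
19 | (13R)-6β-acetoxy-9α,13;15,16-diepoxylabd-14-ene | CC(=O)O[C@@H]1C[C@@H](C)[C@]2(CC[C@]3(C=COC3)O2)[C@@]2(C)CCCC(C)(C)[C@H]12 | target

**Step count**
Total steps: 11. Longest linear sequence: 10 (steps 1–7 and 9–11).

**Steps most likely to fail**

**Step 2 (asymmetric Diels–Alder).** The gem-dimethyl terminus makes diene 3 slow. The strongly acidic catalyst may only protodesilylate it, or it may give low ee. The fallback sets out from 3 and 4 and comes back at 5. The annulation is run racemically with the achiral mixed Lewis acid AlBr3/AlMe3 (10:1, toluene/CH2Cl2, −5 °C), which drives doubly hindered partners through a stepwise Mukaiyama–Michael/Michael path. Absolute configuration is then secured by resolution instead of catalysis: preparative chiral SFC of the racemate gives 5 and its mirror image, the (4aS,8aR)-adduct F1, which is discarded.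

**Step 9 (epoxide opening).** There are three failure modes:
- The furylmethyl Grignard is ambident and can attack through furan C2.
- Magnesium salts can trigger a Meinwald rearrangement of the neopentyl spiro-epoxide.
- The 6β-alkoxide could attack C9 across the ring.

The fallback sets out from 12 (and 15) and comes back at 17, with the polarity at C11 reversed. OsO4 (2 mol %)/NMO dihydroxylates the exocyclic alkene from the α face to give drimane-6β,9α,11-triol F2. TEMPO/PhI(OAc)2 oxidises only the primary alcohol to give 6β,9α-dihydroxydriman-11-al F3. Chloride 15 and PPh3 give (furan-3-ylmethyl)triphenylphosphonium chloride F4. Its ylide (NaHMDS, 3.2 equiv, THF) converts F3 into 15,16-epoxylabda-11,13(16),14-triene-6β,9α-diol F5 as an E/Z mixture. Diimide (2-nitrobenzenesulfonylhydrazide, Et3N) saturates the C11=C12 bond without touching the furan and gives 17.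

**Step 11 (proposed new step).** There are four failure modes:
- Hydrogen-atom transfer could go to the less hindered C15, which would lead to a 9,16-bridged acetal.
- The N–F salt could fluorinate the furan.
- The product enol ether could react further.
- The selectivity at C13 could be low.

The fallback uses known chemistry only, sets out from 18 and comes back at 19.
- Photooxygenation with singlet oxygen in the presence of a hindered base (O2, rose bengal, hν, iPr2NEt, CH2Cl2, −78 °C) gives 6β-acetoxy-9α,16-dihydroxylabd-13-en-15,16-olide F6.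
- NaBH4 (EtOH, 0 °C) followed by an acidic work-up gives 6β-acetoxy-9α-hydroxylabd-13-en-15,16-olide F7.
- DBU (toluene, 80 °C) closes the O9–C13 bond by oxa-Michael addition to give (13R)-6β-acetoxy-9α,13-epoxylabdan-15,16-olide F8. The 13-epimer is separated and re-equilibrated with DBU.
- Disiamylborane (THF, rt) reduces the γ-lactone but not the acetate, giving the 15-lactol F9.
- MsCl/Et3N (CH2Cl2, 0 °C to reflux) eliminates toward C14 and gives 19.

**Further compounds**
F1 | step 2 | (4aS,8aR)-adduct, mirror image of 5 | O=C1C=C(C)C(=O)[C@]2(C)CC(O[Si](C(C)C)(C(C)C)C(C)C)=CC(C)(C)[C@H]12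
F2 | step 9 | drimane-6β,9α,11-triol | O[C@@H]1C[C@@H](C)[C@](O)(CO)[C@@]2(C)CCCC(C)(C)[C@H]12
F3 | step 9 | 6β,9α-dihydroxydriman-11-al | O[C@@H]1C[C@@H](C)[C@](O)(C=O)[C@@]2(C)CCCC(C)(C)[C@H]12
F4 | step 9 | (furan-3-ylmethyl)triphenylphosphonium chloride | [Cl-].c1ccc(cc1)[P+](Cc1ccoc1)(c1ccccc1)c1ccccc1
F5 | step 9 | 15,16-epoxylabda-11,13(16),14-triene-6β,9α-diol (E/Z mixture) | O[C@@H]1C[C@@H](C)[C@](O)(C=Cc3ccoc3)[C@@]2(C)CCCC(C)(C)[C@H]12
F6 | step 11 | 6β-acetoxy-9α,16-dihydroxylabd-13-en-15,16-olide (C16 epimers) | CC(=O)O[C@@H]1C[C@@H](C)[C@](O)(CCC3=CC(=O)OC3O)[C@@]2(C)CCCC(C)(C)[C@H]12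
F7 | step 11 | 6β-acetoxy-9α-hydroxylabd-13-en-15,16-olide | CC(=O)O[C@@H]1C[C@@H](C)[C@](O)(CCC3=CC(=O)OC3)[C@@]2(C)CCCC(C)(C)[C@H]12
F8 | step 11 | (13R)-6β-acetoxy-9α,13-epoxylabdan-15,16-olide | CC(=O)O[C@@H]1C[C@@H](C)[C@]2(CC[C@]3(CC(=O)OC3)O2)[C@@]2(C)CCCC(C)(C)[C@H]12
F9 | step 11 | (13R)-6β-acetoxy-9α,13;15,16-diepoxylabdan-15-ol (lactol, C15 epimers) | CC(=O)O[C@@H]1C[C@@H](C)[C@]2(CC[C@]3(CC(O)OC3)O2)[C@@]2(C)CCCC(C)(C)[C@H]12
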